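**Plan**

- Retrosynthesis: the C4′ acetate and the C3′ lactone carbonyl are taken back to a bicyclic enol ether; the dioxabicyclo[3.2.1]octane is cut at the acetal bond C1′–O7′, then at C8′–C5′ and C1′–O2′ of the dihydropyran, giving a hydroazulenyl acetaldehyde and a four-carbon γ-silyloxy enal; the ring-fusion bond C5–C9 of the hydroazulene is then traced back to the C5–C10 bond of a trans-decalin.
- Forward: sclareolide is degraded at C11/C12 so that C9 carries nitrogen and C8 a two-carbon arm; one deamination turns rings A and B into the seven- and five-membered carbocycles together; the dihydropyran is then made by [4+2] addition of the aldehyde enamine to the enal, the tetrahydrofuran by acetal exchange, and the lactone by oxidation.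
- Enabling feature: C4 (gem-dimethyl), C5 and C9 (ring fusion), C8 (quaternary methyl carbon) and C10 (methylene carbon) of the target are C4, C5, C9, C8 and C10 of a labdane trans-decalin of the same absolute configuration; an equatorial leaving group on C9 is antiperiplanar to the C10–C5 bond, and the angular methyl on C10 becomes the exocyclic methylene.
- Stereochemistry: C5 is from sclareolide; C8 is re-set in the radical addition by the axial C10 methyl; C9 is set by inversion in the 1,2-shift (cis fusion); C6′ is from (R)-methyl 2-hydroxybut-3-enoate; C8′ and C5′ come from the face-selective [4+2] step; C1′ is fixed by the bridge; C4′ comes from epoxidation anti to the bridge that carries the hydroazulene.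

Key step: step 11

Remark: methyl 2-hydroxybut-3-enoate is used as its (R)-enantiomer, assumed to be purchasable as such; the C–O bond at this carbon is never broken, so it becomes C6′ unchanged.

Remark: labdane/drimane numbering is kept for the carbocycle, also after the rearrangement. Primed locants are those of the 2,7-dioxabicyclo[3.2.1]octane: C1′ acetal bridgehead, O2′, C3′, C4′, C5′ bridgehead, C6′, O7′, C8′ one-carbon bridge.

**Route**

Step 1
Reactants: 1 (+)-sclareolide
Product: 2 11-hydroxysclareolide (hydroxyl on the lactone α-carbon C11; either C11 epimer)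
Conditions: KHMDS, THF, −78 °C; 2-(phenylsulfonyl)-3-phenyloxaziridine, −78 °C; AcOH quench
Reagents that add atoms: 2-(phenylsulfonyl)-3-phenyloxaziridine, O=S(=O)(c1ccccc1)N1OC1c1ccccc1
Why: Enolate α-hydroxylation of the γ-lactone with an N-sulfonyloxaziridine; the C11 configuration does not matter because that stereocentre is erased in step 3.

Step 2
Reactants: 2 11-hydroxysclareolide
Product: 3 13,14,15,16-tetranorlabdane-8α,11,12-triol
Conditions: LiAlH4, THF, 0 °C → reflux; aqueous work-up
Reagents that add atoms: none
Why: Hydride reduction of the lactone frees the tertiary 8α-hydroxyl and gives the 11,12-glycol without touching any stereocentre that is kept.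

Step 3
Reactants: 3 13,14,15,16-tetranorlabdane-8α,11,12-triol
Product: 4 8α-hydroxydriman-11-al (equatorial 9β-formyl)
Conditions: NaIO4, THF/H2O, 0 °C → rt
Reagents that add atoms: none
Why: Periodate glycol cleavage removes C12 as formaldehyde and leaves the C9 aldehyde, which is already the more stable equatorial epimer.

Step 4
Reactants: 4 8α-hydroxydriman-11-al
Product: 5 8α-hydroxydriman-11-oic acid
Conditions: NaClO2, NaH2PO4, 2-methyl-2-butene, t-BuOH/H2O, rt
Reagents that add atoms: sodium chlorite, [Na+].[O-]Cl=O
Why: Pinnick oxidation converts the hindered aldehyde to the acid in a buffered medium that avoids retro-aldol opening of the β-hydroxy carbonyl unit.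

Step 5
Reactants: 5 8α-hydroxydriman-11-oic acid
Product: 8 trans-fused cyclic carbamate of 9β-amino-11-nordriman-8α-ol (sclareolide in which C11H2 is replaced by NH), via acyl azide 6 (not isolated), via isocyanate 7 (not isolated)
Conditions: (PhO)2P(O)N3, Et3N, toluene, rt → 100 °C
Reagents that add atoms: diphenylphosphoryl azide, [N-]=[N+]=NP(=O)(Oc1ccccc1)Oc1ccccc1
Why: Curtius rearrangement goes with retention at C9, and the isocyanate is captured by the neighbouring 8α-hydroxyl in a ring of the same trans-diequatorial geometry as the lactone of sclareolide, so nitrogen ends equatorial (β) on C9.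

Step 6
Reactants: 8 cyclic carbamate
Product: 9 N-Boc cyclic carbamate
Conditions: Boc2O, DMAP (cat.), Et3N, MeCN, rt → 40 °C
Reagents that add atoms: di-tert-butyl dicarbonate, CC(C)(C)OC(=O)OC(=O)OC(C)(C)C
Why: N-acylation of the oxazolidinone activates the ring carbonyl for selective cleavage and installs the nitrogen protecting group.

Step 7
Reactants: 9 N-Boc cyclic carbamate
Product: 10 tert-butyl (8α-hydroxy-11-nordriman-9β-yl)carbamate
Conditions: Cs2CO3 (cat.), MeOH, rt
Reagents that add atoms: none
Why: Methanolysis of an N-Boc oxazolidinone occurs at the endocyclic carbonyl, and the tertiary methyl carbonate so formed is transesterified to dimethyl carbonate, which frees the tertiary alcohol beside the Boc-protected amine.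

Step 8
Reactants: 10 tert-butyl (8α-hydroxy-11-nordriman-9β-yl)carbamate
Product: 12 caesium oxalate of the 8α-alcohol, via methyl oxalate 11 (not isolated)
Conditions: ClC(O)CO2Me, Et3N, DMAP (cat.), CH2Cl2, 0 °C → rt; then 1 M aq. CsOH (1.0 equiv), THF, rt
Reagents that add atoms: methyl chlorooxoacetate, COC(=O)C(=O)Cl; caesium hydroxide, [Cs+].[OH-]
Why: The small, very electrophilic chlorooxoacetate acylates the tertiary alcohol, and one equivalent of hydroxide saponifies only the unhindered methyl ester half, giving the alkyl oxalate salt used as radical precursor.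

Step 9
Reactants: 12 caesium oxalate; 13 phenyl vinyl sulfone
Product: 14 tert-butyl [8β-methyl-8α-(2-phenylsulfonylethyl)-11-nordriman-9β-yl]carbamate (arm equatorial, C8 methyl axial)
Conditions: Ir[dF(CF3)ppy]2(dtbbpy)PF6 (1 mol%), 13 (1.5 equiv), H2O (10 equiv), DME/DMF 3:1, blue LEDs, 60 °C
Reagents that add atoms: none
Why: Photoredox Giese reaction in which oxidation of the oxalate and loss of two CO2 give the C8 tertiary radical, which adds to the vinyl sulfone from the equatorial α-face, anti to the axial C10 methyl, so the arm becomes equatorial and the C8 methyl stays axial; the α-sulfonyl radical is then reduced and protonated.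

Step 10
Reactants: 14 Boc-amino sulfone
Product: 15 8β-methyl-8α-(2-phenylsulfonylethyl)-11-nordriman-9β-amine (equatorial amine)
Conditions: TFA/CH2Cl2 1:4, 0 °C → rt; aq. NaHCO3
Reagents that add atoms: none
Why: Acidolysis of the tert-butyl carbamate frees the amine, and the sulfone and the saturated skeleton are inert to acid.

Step 11
Reactants: 15 equatorial 9β-amine
Product: 17 cis-hydroazulene sulfone (4,4-dimethyl; 10-methylene; 8β-methyl; 8α-(2-phenylsulfonylethyl); H5 and H9 cis), via diazonium acetate 16 (not isolated)
Conditions: NaNO2 (3 equiv), NaOAc, AcOH/H2O 4:1, 0 °C → rt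
Reagents that add atoms: none
Why: Proposed new method: nitrosation converts the equatorial amine into diazonium ion 16, which cannot eliminate because both neighbours (C8 and C10) are quaternary, so N2 leaves with a 1,2-shift of the antiperiplanar C10–C5 bond, and the tertiary C10 cation then gives up a methyl proton to the acetate of the ion pair to form the exocyclic methylene. The closest known reaction types are the Demjanov-type deaminative alkyl shift of equatorial cyclohexylamines and the solvolytic Wagner–Meerwein rearrangement of angularly methylated decalyl sulfonates to hydroazulenes; a deaminative shift on a 9-aminodecalin flanked by two quaternary carbons has not been shown. No ring is closed by cyclisation: the seven-membered ring is ring A enlarged by insertion of C9 between C5 and C10, and the five-membered ring is ring B contracted by extrusion of C10, both through the one suprafacial 1,2-shift. The new stereocentre C9 is fixed by the mechanism, since C5 attacks the backside of the carbon that loses N2 (inversion at C9, retention at C5), which leaves H5 and H9 cis. The step needs C5 to migrate in preference to C7, whose bond to C8 is also antiperiplanar, and the proton to leave from the methyl group and not from C1 or C9; the first is secured by the better migrating ability of the tertiary ring-fusion carbon, the relief of the 1,3-diaxial methyl/methyl strain and the inductive penalty that the sulfonylethyl arm places on a C8 cation, the second by the acetate lying next to the freely rotating methyl group, by H9 being nearly orthogonal to the vacant orbital, and by the cold buffered medium, which stops acid-catalysed migration of the double bond.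

Step 12
Reactants: 17 cis-hydroazulene sulfone
Product: 18 2-(hydroazulen-8α-yl)acetaldehyde (4,4-dimethyl; 10-methylene; 8β-methyl; H5 and H9 cis)
Conditions: n-BuLi (1.1 equiv), THF, −78 °C; Me3SiOOSiMe3, −78 °C → rt
Reagents that add atoms: bis(trimethylsilyl) peroxide, C[Si](C)(C)OO[Si](C)(C)C
Why: Oxidative desulfonylation, in which the α-sulfonyl carbanion is oxygenated by the silyl peroxide and the α-silyloxy sulfone collapses to the aldehyde with loss of sulfinate, a known conversion of primary sulfones into aldehydes that leaves the alkene alone.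

Step 13
Reactants: 19 methyl (R)-2-hydroxybut-3-enoate
Product: 20 methyl (R)-2-(triethylsilyloxy)but-3-enoate
Conditions: Et3SiCl, imidazole, CH2Cl2, 0 °C
Reagents that add atoms: chlorotriethylsilane, CC[Si](Cl)(CC)CC
Why: Silylation of the secondary alcohol under mild base does not touch the stereocentre and blocks later furan formation from the γ-hydroxy enal.

Step 14
Reactants: 20 methyl (R)-2-(triethylsilyloxy)but-3-enoate; 21 acrolein
Product: 22 methyl (2R,3E)-5-oxo-2-(triethylsilyloxy)pent-3-enoate
Conditions: 21 (5 equiv), second-generation Hoveyda–Grubbs catalyst (H2IMes)Cl2Ru=CH(2-iPrOC6H4) (5 mol%), CH2Cl2, 40 °C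
Reagents that add atoms: none
Why: Olefin cross-metathesis of the protected allylic ether with excess acrolein gives the (E)-enal under neutral conditions that should not epimerise the acidic γ-position.

Step 15
Reactants: 18 2-(hydroazulen-8α-yl)acetaldehyde; 22 γ-silyloxy enal
Product: 24 2-(pyrrolidin-1-yl)-3-(hydroazulen-8α-yl)-4-[(R)-(methoxycarbonyl)(triethylsilyloxy)methyl]-3,4-dihydro-2H-pyran (2,3-trans; 3,4-trans), via pyrrolidine enamine 23 (not isolated)
Conditions: pyrrolidine (1.1 equiv), 4 Å MS, benzene, rt; evaporate; 22 (1.2 equiv), MeCN, 0 °C → rt; used crude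
Reagents that add atoms: pyrrolidine, C1CCNC1
Why: Inverse-electron-demand hetero-Diels–Alder reaction of the (E)-enamine with the enal through the amine-endo transition state gives the 3,4-trans dihydropyran; the new C–C bond is expected to form anti to ring-fusion carbon C9 on the enamine (C7 eclipsing the double bond, methyl outside) and anti to the silyloxy group on the enal (Felkin–Anh arrangement with the ester inside), and these two preferences lead to the same isomer.

Step 16
Reactants: 24 aminal dihydropyran
Product: 25 methyl (6′R)-8′-(hydroazulen-8α-yl)-2′,7′-dioxabicyclo[3.2.1]oct-3′-ene-6′-carboxylate (ester exo, syn to C8′; hydroazulenyl syn to the enol ether bridge)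
Conditions: Bu4NF, AcOH (1.5 equiv each), THF, 0 °C → 40 °C
Reagents that add atoms: none
Why: Buffered fluoride removes the silyl group and acetic acid protonates the aminal nitrogen, so pyrrolidine leaves and the freed C6′ hydroxyl closes on the oxocarbenium carbon C1′ (intramolecular transacetalisation, five-membered ring), while the enol ether and the methylene, which need stronger acid, are left alone; C1′ takes the only configuration the bridge allows.

Step 17
Reactants: 25 bicyclic enol ether
Product: 27 3′,4′-dihydroxy bicyclic acetal (lactol at C3′; C4′ hydroxyl anti to C8′), via glycal-type epoxide 26 (not isolated)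
Conditions: DMDO (1.05 equiv), acetone/CH2Cl2, −78 → −20 °C; then H2O, THF, 0 °C
Reagents that add atoms: dimethyldioxirane, CC1(C)OO1; water, O
Why: The electrophilic dioxirane epoxidises the electron-rich enol ether far faster than the 1,1-disubstituted alkene and from the face anti to the one-carbon bridge that carries the hydroazulene; water then opens the epoxide at the anomeric carbon, so the C4′–O bond and its configuration are kept.

Step 18
Reactants: 27 lactol diol
Product: 28 4′-hydroxy-3′-oxo bicyclic lactone (α-hydroxy δ-lactone)
Conditions: TEMPO (20 mol%), PhI(OAc)2 (1.5 equiv), CH2Cl2, rt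
Reagents that add atoms: none
Why: Oxoammonium oxidation (TEMPO/PhI(OAc)2) converts the lactol to the lactone much faster than it oxidises the hindered secondary C4′ alcohol and does not touch the alkene.

Step 19
Reactants: 28 hydroxy lactone
Product: 29 CNP0215240.1
Conditions: Ac2O, pyridine, DMAP (cat.), CH2Cl2, 0 °C → rt
Reagents that add atoms: acetic anhydride, CC(=O)OC(C)=O
Why: DMAP-catalysed acetylation of the secondary alcohol completes the target under conditions too mild to epimerise C4′ or C6′.

**Compound list**

1 | (+)-sclareolide | C[C@]12CCCC(C)(C)[C@@H]1CC[C@@]3(C)OC(=O)C[C@H]23 | starting material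
2 | 11-hydroxysclareolide (C11 unspecified) | C[C@]12CCCC(C)(C)[C@@H]1CC[C@@]3(C)OC(=O)C(O)[C@H]23 | intermediate
3 | 13,14,15,16-tetranorlabdane-8α,11,12-triol | C[C@]12CCCC(C)(C)[C@@H]1CC[C@@](C)(O)[C@@H]2C(O)CO | intermediate
4 | 8α-hydroxydriman-11-al | C[C@]12CCCC(C)(C)[C@@H]1CC[C@@](C)(O)[C@@H]2C=O | intermediate
5 | 8α-hydroxydriman-11-oic acid | C[C@]12CCCC(C)(C)[C@@H]1CC[C@@](C)(O)[C@@H]2C(=O)O | intermediate
6 | 8α-hydroxydriman-11-oyl azide | C[C@]12CCCC(C)(C)[C@@H]1CC[C@@](C)(O)[C@@H]2C(=O)N=[N+]=[N-] | intermediate
7 | 9β-isocyanato-11-nordriman-8α-ol | C[C@]12CCCC(C)(C)[C@@H]1CC[C@@](C)(O)[C@@H]2N=C=O | intermediate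
8 | trans-fused cyclic carbamate of 9β-amino-11-nordriman-8α-ol | C[C@]12CCCC(C)(C)[C@@H]1CC[C@@]3(C)OC(=O)N[C@H]23 | intermediate
9 | N-Boc cyclic carbamate | C[C@]12CCCC(C)(C)[C@@H]1CC[C@@]3(C)OC(=O)N(C(=O)OC(C)(C)C)[C@H]23 | intermediate
10 | tert-butyl (8α-hydroxy-11-nordriman-9β-yl)carbamate | C[C@]12CCCC(C)(C)[C@@H]1CC[C@@](C)(O)[C@@H]2NC(=O)OC(C)(C)C | intermediate
11 | methyl oxalate of 10 | C[C@]12CCCC(C)(C)[C@@H]1CC[C@@](C)(OC(=O)C(=O)OC)[C@@H]2NC(=O)OC(C)(C)C | intermediate
12 | caesium oxalate of 10 | C[C@]12CCCC(C)(C)[C@@H]1CC[C@@](C)(OC(=O)C(=O)[O-])[C@@H]2NC(=O)OC(C)(C)C.[Cs+] | intermediate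
13 | phenyl vinyl sulfone | C=CS(=O)(=O)c1ccccc1 | starting material
14 | tert-butyl [8β-methyl-8α-(2-phenylsulfonylethyl)-11-nordriman-9β-yl]carbamate | C[C@]12CCCC(C)(C)[C@@H]1CC[C@@](C)(CCS(=O)(=O)c3ccccc3)[C@@H]2NC(=O)OC(C)(C)C | intermediate
15 | 8β-methyl-8α-(2-phenylsulfonylethyl)-11-nordriman-9β-amine | C[C@]12CCCC(C)(C)[C@@H]1CC[C@@](C)(CCS(=O)(=O)c3ccccc3)[C@@H]2N | intermediate
16 | 9β-diazonium acetate of 15 | C[C@]12CCCC(C)(C)[C@@H]1CC[C@@](C)(CCS(=O)(=O)c3ccccc3)[C@@H]2[N+]#N.CC(=O)[O-] | intermediate
17 | cis-hydroazulene sulfone (10-methylene, 8β-methyl, 8α-(2-phenylsulfonylethyl), 5αH, 9αH) | C=C1CCCC(C)(C)[C@@H]2CC[C@@](C)(CCS(=O)(=O)c3ccccc3)[C@H]12 | intermediate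
18 | 2-(hydroazulen-8α-yl)acetaldehyde | C=C1CCCC(C)(C)[C@@H]2CC[C@@](C)(CC=O)[C@H]12 | intermediate
19 | methyl (R)-2-hydroxybut-3-enoate | C=C[C@@H](O)C(=O)OC | starting material
20 | methyl (R)-2-(triethylsilyloxy)but-3-enoate | C=C[C@@H](O[Si](CC)(CC)CC)C(=O)OC | intermediate
21 | acrolein | C=CC=O | starting material
22 | methyl (2R,3E)-5-oxo-2-(triethylsilyloxy)pent-3-enoate | O=C/C=C/[C@@H](O[Si](CC)(CC)CC)C(=O)OC | intermediate
23 | (E)-pyrrolidine enamine of 18 | C=C1CCCC(C)(C)[C@@H]2CC[C@@](C)(/C=C/N3CCCC3)[C@H]12 | intermediate
24 | 2-pyrrolidinyl-3,4-dihydro-2H-pyran adduct (2,3-trans, 3,4-trans) | C=C1CCCC(C)(C)[C@@H]2CC[C@@](C)([C@@H]3[C@@H](N4CCCC4)OC=C[C@H]3[C@@H](O[Si](CC)(CC)CC)C(=O)OC)[C@H]12 | intermediate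
25 | methyl (6′R)-8′-(hydroazulen-8α-yl)-2′,7′-dioxabicyclo[3.2.1]oct-3′-ene-6′-carboxylate | C=C1CCCC(C)(C)[C@@H]2CC[C@@](C)([C@@H]3[C@@H]4OC=C[C@H]3[C@H](C(=O)OC)O4)[C@H]12 | intermediate
26 | 3′,4′-epoxide of 25 (oxygen anti to C8′) | C=C1CCCC(C)(C)[C@@H]2CC[C@@](C)([C@@H]3[C@@H]4O[C@H]5O[C@H]5[C@H]3[C@H](C(=O)OC)O4)[C@H]12 | intermediate
27 | 3′,4′-dihydroxy bicyclic acetal (lactol, C3′ unspecified) | C=C1CCCC(C)(C)[C@@H]2CC[C@@](C)([C@@H]3[C@@H]4OC(O)[C@@H](O)[C@H]3[C@H](C(=O)OC)O4)[C@H]12 | intermediate
28 | 4′-hydroxy-3′-oxo bicyclic lactone | C=C1CCCC(C)(C)[C@@H]2CC[C@@](C)([C@@H]3[C@@H]4OC(=O)[C@@H](O)[C@H]3[C@H](C(=O)OC)O4)[C@H]12 | intermediate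
29 | CNP0215240.1 | C=C1CCCC(C)(C)[C@@H]2CC[C@@](C)([C@@H]3[C@@H]4OC(=O)[C@@H](OC(C)=O)[C@H]3[C@H](C(=O)OC)O4)[C@H]12 | target

**Step count**

Total: 19 steps. Longest linear sequence: 17 steps (steps 1–12 and 15–19, from sclareolide); the enal branch is 2 steps (13 and 14).

**Steps most likely to fail**

Step 11. The other antiperiplanar bond (C8–C7) may migrate, the C10 cation may be captured by acetate or water, or the proton may be lost from C1 so that the double bond ends in the ring. The fallback moves to the oxygen series and uses known reactions only. Amine 15 would be condensed with 3,5-di-tert-butyl-1,2-benzoquinone and the imine hydrolysed with aqueous acid to give the C9 ketone F1. LiAlH4 should add from the α-face, away from the two axial methyl groups, to give the equatorial 9β-alcohol F2, which would be converted into the mesylate F3 (MsCl, Et3N, DMAP). Buffered acetolysis (KOAc, AcOH, 60–80 °C) is the known solvolytic rearrangement of decalyl sulfonates to hydroazulenes, in which ionisation is assisted by the antiperiplanar ring-fusion bond; it would give the hydroazulene as its trisubstituted ring olefin F4 (C1=C10). A photoredox/chromium dual-catalysed contra-thermodynamic positional isomerisation (photo-oxidant, CrCl3, pyridine base, MeOH, blue light), which protonates an allylchromium intermediate at its more substituted end, would then move the double bond to the exocyclic position and return to 17.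

Step 15. Facial selectivity may be poor, so that both 3,4-trans adducts form; bond formation between two hindered carbons may be slow; and the acidic γ-position of the enal may enolise. The fallback replaces substrate control by reagent control. Aldehyde 18 would be condensed with one equivalent of (R)-2-[diphenyl(trimethylsilyloxy)methyl]pyrrolidine to give the chiral enamine F5, in which the diarylmethyl group shields one face, as in the known additions of diarylprolinol silyl ether enamines to electron-poor alkenes. Addition to enal 22 would then be directed by the amine, with the usual syn (ring-trans) topology, to give the 2-aminodihydropyran F6. Treatment of this adduct under the conditions of step 16 would release the amine and return to 25.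

Step 17. The exocyclic methylene may be epoxidised alongside the enol ether, the oxidant may attack the wrong face, or the diol may be over-oxidised in step 18. The fallback introduces the C4′ oxygen by enolate chemistry. Enol ether 25 would be oxidised with pyridinium chlorochromate, a known conversion of cyclic enol ethers into lactones, to give the saturated δ-lactone F7. Its potassium enolate (KHMDS, THF, −78 °C), formed at the unhindered lactone methylene, would be hydroxylated with 2-(phenylsulfonyl)-3-phenyloxaziridine from the face anti to the bridge that carries the hydroazulene, giving hydroxy lactone 28 ahead of step 19.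

**Further compounds**

F1 | step 11 | 8β-methyl-8α-(2-phenylsulfonylethyl)-11-nordriman-9-one | C[C@]12CCCC(C)(C)[C@@H]1CC[C@@](C)(CCS(=O)(=O)c3ccccc3)C2=O
F2 | step 11 | 8β-methyl-8α-(2-phenylsulfonylethyl)-11-nordriman-9β-ol | C[C@]12CCCC(C)(C)[C@@H]1CC[C@@](C)(CCS(=O)(=O)c3ccccc3)[C@@H]2O
F3 | step 11 | 9β-methanesulfonate of F2 | C[C@]12CCCC(C)(C)[C@@H]1CC[C@@](C)(CCS(=O)(=O)c3ccccc3)[C@@H]2OS(C)(=O)=O
F4 | step 11 | cis-hydroazulene sulfone with ring double bond C1=C10 (10-methyl) | CC1=CCCC(C)(C)[C@@H]2CC[C@@](C)(CCS(=O)(=O)c3ccccc3)[C@H]12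
F5 | step 15 | (E)-enamine of 18 with (R)-2-[diphenyl(trimethylsilyloxy)methyl]pyrrolidine | C=C1CCCC(C)(C)[C@@H]2CC[C@@](C)(/C=C/N3CCC[C@@H]3C(c3ccccc3)(c3ccccc3)O[Si](C)(C)C)[C@H]12
F6 | step 15 | 2-aminodihydropyran adduct of F5 and 22 | C=C1CCCC(C)(C)[C@@H]2CC[C@@](C)([C@@H]3[C@@H](N4CCC[C@@H]4C(c4ccccc4)(c4ccccc4)O[Si](C)(C)C)OC=C[C@H]3[C@@H](O[Si](CC)(CC)CC)C(=O)OC)[C@H]12
F7 | step 17 | methyl (6′R)-8′-(hydroazulen-8α-yl)-3′-oxo-2′,7′-dioxabicyclo[3.2.1]octane-6′-carboxylate | C=C1CCCC(C)(C)[C@@H]2CC[C@@](C)([C@@H]3[C@@H]4OC(=O)C[C@H]3[C@H](C(=O)OC)O4)[C@H]12
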